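## Retrosynthetic overview

1. The target is epicatechin-(4β→8)-epifisetinidol-(4β→8)-catechin. It comes from a fully protected trimer in one hydrogenolysis that removes eleven O-benzyl groups and three aryl bromine caps.
2. The trimer comes from two cationic flavan-4-yl to C8 couplings. The upper bond is made first (epicatechin C4 onto C8 of the 5-deoxy middle unit, whose C6 is blocked by Br), the lower bond second (middle C4 onto C8 of catechin). Both go anti to a 3α-OH and give 4β.
3. The upper and lower units come from (−)-epicatechin and (+)-catechin, so their rings are bought, not made.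
4. Key disconnection, in the middle unit: the C4–C4a bond of a (2R)-flavan-3-one. A terminal alkyne is turned into an α-oxo gold carbene, an enolonium equivalent with an electrophilic ketone α-carbon. The nucleophilic ring A carbon attacks it and closes ring C, the only ring formed in the route.
5. The alkyne is an (S)-aryl propargyl ether, made by copper-catalysed enantioconvergent etherification of a racemic propargylic acetate with 3-(benzyloxy)phenol. C2 then controls C3 (hydride), and C3 controls C4.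

Assumption: (R,R)-Ph-pybox is taken as the ligand antipode that gives the (S)-ether in step 2 (if the sense is opposite, its commercial mirror image is used), and (−)-epicatechin is taken as a bulk commercial natural product.

## Route

Step 1
Reactants: 1 3,4-bis(benzyloxy)benzaldehyde; 2 ethynylmagnesium bromide (HC≡CMgBr, THF solution)
Product: 4 rac-1-[3,4-bis(benzyloxy)phenyl]prop-2-yn-1-yl acetate, via bromomagnesium propargylic alkoxide 3 (not isolated)
Conditions: HC≡CMgBr (1.2 equiv), THF, 0 °C; then Ac2O (1.5 equiv), 0 °C → rt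
Reagents that add atoms: acetic anhydride CC(=O)OC(C)=O
Why: Grignard 1,2-addition to the aldehyde followed by in-flask O-acetylation of the magnesium alkoxide gives the propargylic ester in one operation, and the racemic stereocentre is of no concern because step 2 passes through a planar intermediate.

Step 2
Reactants: 4 rac-1-[3,4-bis(benzyloxy)phenyl]prop-2-yn-1-yl acetate; 5 3-(benzyloxy)phenol
Product: 6 (S)-1,2-bis(benzyloxy)-4-{1-[3-(benzyloxy)phenoxy]prop-2-yn-1-yl}benzene
Conditions: (CuOTf)2·C6H6 (2.5 mol%), (R,R)-Ph-pybox (6 mol%), i-Pr2NEt (1.2 equiv), ClCH2CH2Cl, 0 °C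
Reagents that add atoms: none
Why: Copper-catalysed enantioselective propargylic substitution, in which the copper acetylide of 4 loses acetate to give a planar copper allenylidene so that both enantiomers of 4 converge, and the phenol oxygen adds to the γ-carbon inside the pybox pocket to set the (S)-centre that becomes C2 (R) of the flavan.

Step 3 (key step)
Reactants: 6 (S)-1,2-bis(benzyloxy)-4-{1-[3-(benzyloxy)phenoxy]prop-2-yn-1-yl}benzene
Product: 8 (2R)-7,3',4'-tris(benzyloxy)flavan-3-one, via alpha-oxo gold carbene 7 (not isolated)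
Conditions: [(Me4tBuXPhos)Au]NTf2 (5 mol%; Me4tBuXPhos = di-tert-butyl(2',4',6'-triisopropyl-3,4,5,6-tetramethylbiphenyl-2-yl)phosphine), 2,6-dichloropyridine N-oxide (1.3 equiv), ClCH2CH2Cl, rt
Reagents that add atoms: 2,6-dichloropyridine N-oxide [O-][n+]1c(Cl)cccc1Cl
Why: Gold-catalysed alkyne oxidation with arylative cyclisation, in which Markovnikov attack of the N-oxide on the alkyne bound to cationic monovalent gold and N–O cleavage give an α-oxo gold carbene whose ketone α-carbon (future C4) is electrophilic, the ring A carbon para to the benzyloxy group attacks it in Friedel–Crafts fashion and protodeauration closes ring C, so two innately nucleophilic carbons are joined while the C2 stereocentre is not touched.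

Step 4
Reactants: 8 (2R)-7,3',4'-tris(benzyloxy)flavan-3-one
Product: 9 (2R,3R)-7,3',4'-tri-O-benzylepifisetinidol
Conditions: LiBH(s-Bu)3 (1.5 equiv), LiBr, THF, −78 °C; aqueous quench
Reagents that add atoms: none
Why: Substrate-controlled ketone reduction with a bulky borohydride, which with the 2-aryl group equatorial attacks along the equatorial trajectory from the β face and leaves the axial 3α-OH, setting C3 (R) cis to the aryl group as known for the flavan-3-one derived from tetra-O-benzylcatechin.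

Step 5
Reactants: 9 (2R,3R)-7,3',4'-tri-O-benzylepifisetinidol
Product: 10 4β-methoxy-7,3',4'-tri-O-benzylepifisetinidol (2,3-cis-3,4-trans)
Conditions: DDQ (1.5 equiv), MeOH (10 equiv), CH2Cl2, rt
Reagents that add atoms: methanol CO
Why: DDQ benzylic oxidation, in which hydride abstraction from C4 (its ring carbon C4a is para to the 7-benzyloxy group and ortho to the O1-bearing carbon) gives a quinone-methide-type cation that methanol traps anti to the axial 3α-OH to give the 4β ether.

Step 6
Reactants: 10 4β-methoxy-7,3',4'-tri-O-benzylepifisetinidol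
Product: 11 6-bromo-4β-methoxy-7,3',4'-tri-O-benzylepifisetinidol
Conditions: NBS (1.05 equiv), CH2Cl2, −20 °C
Reagents that add atoms: N-bromosuccinimide O=C1CCC(=O)N1Br
Why: Electrophilic aromatic bromination goes to C6, the unhindered position ortho to the 7-benzyloxy group and para to O1, which blocks the site where a 5-deoxyflavan would otherwise be alkylated and further disarms the C4 ether.

Step 7
Reactants: 12 (−)-epicatechin
Product: 13 5,7,3',4'-tetra-O-benzyl-(−)-epicatechin
Conditions: BnBr (4.4 equiv), K2CO3, DMF, 0 °C → rt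
Reagents that add atoms: benzyl bromide BrCc1ccccc1
Why: Williamson etherification of the four acidic phenols leaves the secondary 3-OH and both stereocentres untouched.

Step 8
Reactants: 13 5,7,3',4'-tetra-O-benzyl-(−)-epicatechin
Product: 14 4β-(2-ethoxyethoxy)-5,7,3',4'-tetra-O-benzylepicatechin
Conditions: DDQ (2 equiv), EtOCH2CH2OH, CH2Cl2, rt
Reagents that add atoms: 2-ethoxyethanol CCOCCO
Why: DDQ benzylic oxidation at C4 of the very electron-rich ring A gives the flavan-4-yl cation, which the alcohol traps anti to the 3α-OH, installing a bidentate leaving group as the 4β ether.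

Step 9
Reactants: 14 4β-(2-ethoxyethoxy)-5,7,3',4'-tetra-O-benzylepicatechin
Product: 15 6,8-dibromo-4β-(2-ethoxyethoxy)-5,7,3',4'-tetra-O-benzylepicatechin
Conditions: NBS (2.1 equiv), CH2Cl2, −20 °C → rt
Reagents that add atoms: N-bromosuccinimide O=C1CCC(=O)N1Br
Why: Twofold electrophilic aromatic bromination caps both nucleophilic ring A positions, so this unit can act only as an electrophile and cannot self-condense while it waits for the weak nucleophile of step 10.

Step 10
Reactants: 15 6,8-dibromo-4β-(2-ethoxyethoxy)-5,7,3',4'-tetra-O-benzylepicatechin; 11 6-bromo-4β-methoxy-7,3',4'-tri-O-benzylepifisetinidol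
Product: 16 [6,8-dibromo-5,7,3',4'-tetra-O-benzylepicatechin]-(4β→8)-[6-bromo-4β-methoxy-7,3',4'-tri-O-benzylepifisetinidol]
Conditions: 15 (1.2 equiv), Yb(OTf)3 (1 equiv), 4 Å MS, CH2Cl2, 0 °C → rt
Reagents that add atoms: none
Why: Lewis-acid-mediated Friedel–Crafts flavanylation under armed–disarmed control, in which Yb(OTf)3 chelates and ionises only the bidentate 2-ethoxyethoxy group on the 5,7-dioxygenated unit 15, the monodentate methoxy group on the 5-deoxy brominated unit 11 stays in place, the only free activated ring A position is C8 of 11, and attack anti to the 3α-OH of the cation sets the upper C4 as 4β (3,4-trans).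

Step 11
Reactants: 17 (+)-catechin
Product: 18 5,7,3',4'-tetra-O-benzyl-(+)-catechin
Conditions: BnBr (4.4 equiv), K2CO3, DMF, 0 °C → rt
Reagents that add atoms: benzyl bromide BrCc1ccccc1
Why: Williamson etherification of the four phenols leaves the 3-OH and the (2R,3S) stereocentres untouched.

Step 12
Reactants: 16 the (4β→8) dimer with the 4β-methoxy group; 18 5,7,3',4'-tetra-O-benzyl-(+)-catechin
Product: 19 [6,8-dibromo-5,7,3',4'-tetra-O-benzylepicatechin]-(4β→8)-[6-bromo-7,3',4'-tri-O-benzylepifisetinidol]-(4β→8)-[5,7,3',4'-tetra-O-benzylcatechin]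
Conditions: 18 (3 equiv), BF3·OEt2 (2 equiv), CH2Cl2, −20 → 0 °C
Reagents that add atoms: none
Why: Friedel–Crafts flavanylation in which the stronger Lewis acid now ionises the 4-methoxy group of the middle unit, the excess nucleophile 18 reacts at C8 as its most accessible activated position, and approach anti to the 3α-OH and the 2α-aryl group sets the middle C4 as 4β.

Step 13
Reactants: 19 the protected tribromo trimer
Product: 20 epicatechin-(4β→8)-epifisetinidol-(4β→8)-catechin (CNP0270097.1)
Conditions: H2 (1 atm), Pd(OH)2/C, Et3N (3.5 equiv), THF/MeOH/H2O, rt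
Reagents that add atoms: none
Why: Catalytic hydrogenolysis cleaves the eleven benzyl ethers and hydrodehalogenates the three aryl bromides in one operation while triethylamine takes up the HBr that would otherwise cleave the acid-labile interflavan bonds, and no stereocentre is affected.

## Compound list

1 | 3,4-bis(benzyloxy)benzaldehyde | O=Cc1ccc(OCc2ccccc2)c(OCc2ccccc2)c1 | starting material
2 | ethynylmagnesium bromide | C#C[Mg]Br | starting material
3 | bromomagnesium 1-[3,4-bis(benzyloxy)phenyl]prop-2-yn-1-olate (racemic, not isolated) | C#CC(O[Mg]Br)c1ccc(OCc2ccccc2)c(OCc2ccccc2)c1 | intermediate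
4 | rac-1-[3,4-bis(benzyloxy)phenyl]prop-2-yn-1-yl acetate | C#CC(OC(C)=O)c1ccc(OCc2ccccc2)c(OCc2ccccc2)c1 | intermediate
5 | 3-(benzyloxy)phenol | Oc1cccc(OCc2ccccc2)c1 | starting material
6 | (S)-1,2-bis(benzyloxy)-4-{1-[3-(benzyloxy)phenoxy]prop-2-yn-1-yl}benzene | C(c1ccccc1)Oc1cccc(c1)O[C@H](c1ccc(OCc2ccccc2)c(OCc2ccccc2)c1)C#C | intermediate
7 | α-oxo gold carbene [(Me4tBuXPhos)Au=CH–C(=O)–CH(OAr)Ar']NTf2, ether carbon configured as in 6 (not isolated) | O=C(C=[Au][P+](C(C)(C)C)(C(C)(C)C)c1c(C)c(C)c(C)c(C)c1-c1c(C(C)C)cc(C(C)C)cc1C(C)C)[C@H](Oc1cccc(OCc2ccccc2)c1)c1ccc(OCc2ccccc2)c(OCc2ccccc2)c1.O=S(=O)([N-]S(=O)(=O)C(F)(F)F)C(F)(F)F | intermediate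
8 | (2R)-7,3',4'-tris(benzyloxy)flavan-3-one | C(c1ccccc1)Oc1ccc2c(c1)O[C@H](c1ccc(OCc3ccccc3)c(OCc3ccccc3)c1)C(=O)C2 | intermediate
9 | (2R,3R)-7,3',4'-tri-O-benzylepifisetinidol (2,3-cis) | C(c1ccccc1)Oc1ccc2c(c1)O[C@H](c1ccc(OCc3ccccc3)c(OCc3ccccc3)c1)[C@H](O)C2 | intermediate
10 | 4β-methoxy-7,3',4'-tri-O-benzylepifisetinidol (2α-aryl, 3α-OH, 4β-OMe) | C(c1ccccc1)Oc1ccc2c(c1)O[C@H](c1ccc(OCc3ccccc3)c(OCc3ccccc3)c1)[C@H](O)[C@H]2OC | intermediate
11 | 6-bromo-4β-methoxy-7,3',4'-tri-O-benzylepifisetinidol | C(c1ccccc1)Oc1c(Br)cc2c(c1)O[C@H](c1ccc(OCc3ccccc3)c(OCc3ccccc3)c1)[C@H](O)[C@H]2OC | intermediate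
12 | (−)-epicatechin (2R,3R) | Oc1cc(O)c2c(c1)O[C@H](c1ccc(O)c(O)c1)[C@H](O)C2 | starting material
13 | 5,7,3',4'-tetra-O-benzyl-(−)-epicatechin | C(c1ccccc1)Oc1cc(OCc3ccccc3)c2c(c1)O[C@H](c1ccc(OCc3ccccc3)c(OCc3ccccc3)c1)[C@H](O)C2 | intermediate
14 | 4β-(2-ethoxyethoxy)-5,7,3',4'-tetra-O-benzylepicatechin | C(c1ccccc1)Oc1cc(OCc3ccccc3)c2c(c1)O[C@H](c1ccc(OCc3ccccc3)c(OCc3ccccc3)c1)[C@H](O)[C@H]2OCCOCC | intermediate
15 | 6,8-dibromo-4β-(2-ethoxyethoxy)-5,7,3',4'-tetra-O-benzylepicatechin | C(c1ccccc1)Oc1c(Br)c(OCc3ccccc3)c2c(c1Br)O[C@H](c1ccc(OCc3ccccc3)c(OCc3ccccc3)c1)[C@H](O)[C@H]2OCCOCC | intermediate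
16 | protected dimer, upper unit 2α-aryl/3α-OH/4β-aryl, lower unit 2α-aryl/3α-OH/4β-OMe | C(c1ccccc1)Oc1c(Br)c(OCc3ccccc3)c2c(c1Br)O[C@H](c1ccc(OCc3ccccc3)c(OCc3ccccc3)c1)[C@H](O)[C@H]2c1c(OCc3ccccc3)c(Br)cc2c1O[C@H](c1ccc(OCc3ccccc3)c(OCc3ccccc3)c1)[C@H](O)[C@H]2OC | intermediate
17 | (+)-catechin (2R,3S) | Oc1cc(O)c2c(c1)O[C@H](c1ccc(O)c(O)c1)[C@@H](O)C2 | starting material
18 | 5,7,3',4'-tetra-O-benzyl-(+)-catechin | C(c1ccccc1)Oc1cc(OCc3ccccc3)c2c(c1)O[C@H](c1ccc(OCc3ccccc3)c(OCc3ccccc3)c1)[C@@H](O)C2 | intermediate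
19 | protected tribromo trimer (undeca-O-benzyl) | C(c1ccccc1)Oc1c(Br)c(OCc3ccccc3)c2c(c1Br)O[C@H](c1ccc(OCc3ccccc3)c(OCc3ccccc3)c1)[C@H](O)[C@H]2c1c(OCc3ccccc3)c(Br)cc2c1O[C@H](c1ccc(OCc3ccccc3)c(OCc3ccccc3)c1)[C@H](O)[C@H]2c1c(OCc3ccccc3)cc(OCc3ccccc3)c2c1O[C@H](c1ccc(OCc3ccccc3)c(OCc3ccccc3)c1)[C@@H](O)C2 | intermediate
20 | epicatechin-(4β→8)-epifisetinidol-(4β→8)-catechin | Oc1cc(O)c2c(c1)O[C@H](c1ccc(O)c(O)c1)[C@H](O)[C@H]2c1c(O)ccc2c1O[C@H](c1ccc(O)c(O)c1)[C@H](O)[C@H]2c1c(O)cc(O)c2c1O[C@H](c1ccc(O)c(O)c1)[C@@H](O)C2 | target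

## Step count and risks

Total step count: 13.

Longest linear sequence: 9 (steps 1, 2, 3, 4, 5, 6, 10, 12, 13).

**Step 3 (gold carbene ring closure).**
- Risks: the carbene may be over-oxidised by the N-oxide. It may be captured by ring B to give an indan-2-one. Plain hydroarylation to the flav-3-ene may compete. The doubly activated C2–O bond may ionise.
- Fallback: it sets out from 6 and comes back at 8. It makes the same C4–C4a bond with the same reversed polarity, but from a halogen-based α-carbonyl cation synthon instead of a carbene.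
- NBS with catalytic AgNO3 in acetone converts 6 into the bromoalkyne ether F1.
- Neutral hydration with [(XPhos)Au]NTf2 in wet 1,4-dioxane gives the α-bromomethyl ketone F2.
- AgOTf with 2,6-di-tert-butylpyridine in (CF3)2CHOH/CH2Cl2 drives an intramolecular Friedel–Crafts alkylation of ring A by the CH2Br carbon to give 8. C2 is not involved.

**Step 10 (upper interflavan bond).**
- Risks: C8 of 11 is a hindered and weak nucleophile. Conditions strong enough to drive the coupling may also ionise the 4-methoxy group of 11.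
- Fallback: it sets out from 11 (with 15 and 18 unchanged) and comes back at 19. It replaces reactivity-based selection by orthogonal hard/soft leaving groups.
- BnSH and BF3·OEt2 in CH2Cl2 convert 11 into the 4β-benzylsulfanyl flavan F3.
- The C–S bond of F3 is inert to hard Lewis acids, so 15 can be forced onto its C8 with excess BF3·OEt2 at up to rt to give the thioether dimer F4.
- The thiophilic salt AgBF4 in THF/CH2Cl2 with 18 (3 equiv) then ionises only the C–S bond and delivers 19 with the same anti (4β) approach.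

**Step 2 (asymmetric propargylic etherification).**
- Risks: the electron-rich phenol 5 may react through carbon (Friedel–Crafts propargylation followed by cyclisation). The ee may be low with the very electron-rich aryl group.
- Fallback: it sets out from 4 and comes back at 6. It replaces catalytic asymmetric substitution by resolution and stereospecific displacement.
- Candida antarctica lipase B in phosphate buffer/MTBE hydrolyses the fast-reacting (R)-ester to the (R)-propargylic alcohol F5. It leaves the (S)-acetate F6, which is separated.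
- A Mitsunobu reaction of F5 with 5 (PPh3, DIAD, toluene, −20 °C) proceeds with SN2 inversion and gives the (S)-ether 6.

Further compounds
F1 | step 3 | bromoalkyne ether, 1,2-bis(benzyloxy)-4-{1-[3-(benzyloxy)phenoxy]-3-bromoprop-2-yn-1-yl}benzene, ether carbon configured as in 6 | C(c1ccccc1)Oc1cccc(c1)O[C@H](c1ccc(OCc2ccccc2)c(OCc2ccccc2)c1)C#CBr
F2 | step 3 | α-bromomethyl ketone, 1-[3,4-bis(benzyloxy)phenyl]-1-[3-(benzyloxy)phenoxy]-3-bromopropan-2-one, ether carbon configured as in 6 | C(c1ccccc1)Oc1cccc(c1)O[C@H](c1ccc(OCc2ccccc2)c(OCc2ccccc2)c1)C(=O)CBr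
F3 | step 10 | 4β-benzylsulfanyl flavan, 6-bromo-4β-(benzylsulfanyl)-7,3',4'-tri-O-benzylepifisetinidol | C(c1ccccc1)Oc1c(Br)cc2c(c1)O[C@H](c1ccc(OCc3ccccc3)c(OCc3ccccc3)c1)[C@H](O)[C@H]2SCc1ccccc1
F4 | step 10 | thioether dimer, [6,8-dibromo-5,7,3',4'-tetra-O-benzylepicatechin]-(4β→8)-[6-bromo-4β-(benzylsulfanyl)-7,3',4'-tri-O-benzylepifisetinidol] | C(c1ccccc1)Oc1c(Br)c(OCc3ccccc3)c2c(c1Br)O[C@H](c1ccc(OCc3ccccc3)c(OCc3ccccc3)c1)[C@H](O)[C@H]2c1c(OCc3ccccc3)c(Br)cc2c1O[C@H](c1ccc(OCc3ccccc3)c(OCc3ccccc3)c1)[C@H](O)[C@H]2SCc1ccccc1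
F5 | step 2 | (R)-propargylic alcohol, (R)-1-[3,4-bis(benzyloxy)phenyl]prop-2-yn-1-ol | O[C@@H](c1ccc(OCc2ccccc2)c(OCc2ccccc2)c1)C#C
F6 | step 2 | (S)-acetate, (S)-1-[3,4-bis(benzyloxy)phenyl]prop-2-yn-1-yl acetate | CC(=O)O[C@H](c1ccc(OCc2ccccc2)c(OCc2ccccc2)c1)C#C
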